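**Retrosynthetic overview**
1. Side chain: the C7 carbinol comes from chelation-controlled reduction of an α-aryloxy aryl ketone; C7–ring C from an aryl Grignard on a Weinreb amide; C8–O from Mitsunobu inversion of methyl (R)-lactate by the ring B phenol.
2. C2–ring B and C2–H: aryllithium addition to the all-cis γ-lactone, then silane reduction of the cyclic oxocarbenium ion from the face away from the C3 methyl, the C4 methyl and ring A.
3. C3–H and C4–H: hydrogenation of a butenolide anti to ring A. The plan rests on the unit O1–C2–C3(CH3)–C4(CH3) of the oxolane, which one oxidation level higher is a cis-tetrasubstituted C3=C4 alkene in a furanone whose only stereocentre is C5 (ring A).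
4. Butenolide ⇒ (S)-1-(3,4-dimethoxyphenyl)but-2-yn-1-ol + CH3MgBr + CO2 (C4–CH3, C3–C2 and O1–C2 in one flask). This is the only ring-forming step, so the O-heterocycle is in place first and every later stereocentre is relayed from C5.
5. Alkynol ⇒ 3,4-dimethoxybenzaldehyde + propyne by catalytic asymmetric alkynylation.

Key step: step 2

Atom labels: oxolane O1, C2 (ring B), C3, C4, C5 (ring A); side chain C7 (carbinol, ring C), C8 (aryloxy carbon). Rings A and C are 3,4-dimethoxyphenyl; ring B is the 3-methoxy-4-oxyphenyl ring. The target is read as all-cis (2S,3R,4S,5R) in the ring and (7R,8S), erythro, in the side chain.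

Assumption: (R)-BINOL is taken as the ligand antipode that steers the alkynylzinc to the Re face of the aldehyde, the facial sense of this catalyst family with aromatic aldehydes; this gives the (S)-carbinol because propynyl outranks the aryl group.

**Step 1**
Reactants: 1 3,4-dimethoxybenzaldehyde; 2 propyne
Product: 4 (S)-1-(3,4-dimethoxyphenyl)but-2-yn-1-ol, via ethyl(prop-1-yn-1-yl)zinc 3 (not isolated)
Conditions: 2 (4 equiv, condensed), Et2Zn (4 equiv), (R)-BINOL (20 mol%), Cy2NH (5 mol%), Et2O, rt, sealed flask, 16 h; Ti(OiPr)4 (50 mol%), 1 h; then 1, rt; aq. NH4Cl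
Reagents that add atoms: none
Why: Propyne is zincated by Et2Zn and the alkynylzinc adds to the aldehyde held on the BINOL–titanium alkoxide (catalytic asymmetric alkynylation of an aromatic aldehyde); the ligand should direct the propynyl group to the Re face, which sets the future C5 as S.

**Step 2**
Reactants: 4 (S)-1-(3,4-dimethoxyphenyl)but-2-yn-1-ol; 5 methylmagnesium bromide; 6 carbon dioxide
Product: 10 (S)-5-(3,4-dimethoxyphenyl)-3,4-dimethylfuran-2(5H)-one, via bromomagnesium alkoxide 7 (not isolated), via chelated alkenylmagnesium 8 (not isolated), via (Z)-hydroxy acid 9 (not isolated)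
Conditions: 5 (4 equiv, 3 M in Et2O), CuI (10 mol%), THF, 0 °C → 50 °C; cool to −20 °C, dry CO2 (6) bubbled in, → rt; 1 M HCl, 0 °C, then brief stirring at rt
Reagents that add atoms: none
Why: The first equivalent of CH3MgBr deprotonates the carbinol, and alkoxide 7 then directs CuI-catalysed transfer of methyl to the proximal alkyne carbon while magnesium arrives anti on the distal carbon, closing the five-membered oxamagnesacycle 8 (anti-carbomagnesiation of a propargylic alcohol, a known reaction type). CO2 inserts into the alkenyl–Mg bond with retention of alkene geometry, so in 9 the carboxyl group is cis to the carbinol. On acidification the hydroxy acid closes the furanone ring by 5-exo-trig acyl substitution (O1–C2). No new stereocentre is formed, and C5 is carried as an alkoxide whose C–O bond is never broken, so the S configuration of 4 should be retained. The step needs proximal methyl delivery and anti addition; both are secured by the alkoxide, because only that mode gives the five-membered chelate, and the alkyne already carries the C3 methyl. Cold dilute acid is used so that the benzylic, allylic C5–O bond is not ionised during lactonisation.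

**Step 3**
Reactants: 10 (S)-5-(3,4-dimethoxyphenyl)-3,4-dimethylfuran-2(5H)-one
Product: 11 (3R,4S,5R)-5-(3,4-dimethoxyphenyl)-3,4-dimethyldihydrofuran-2(3H)-one (all-cis)
Conditions: H2 (5 atm), 5% Rh/Al2O3, EtOAc, rt
Reagents that add atoms: none
Why: Heterogeneous syn-hydrogenation of the tetrasubstituted alkene should take place on the face opposite ring A, so both methyl groups end cis to the aryl group and C3 (R) and C4 (S) are set by C5; Rh/Al2O3 is chosen over Pd/C to spare the benzylic lactone C–O bond.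

**Step 4**
Reactants: 12 4-bromo-2-methoxyphenol
Product: 13 1-(benzyloxy)-4-bromo-2-methoxybenzene
Conditions: BnBr, K2CO3, DMF, rt
Reagents that add atoms: benzyl bromide, BrCc1ccccc1
Why: Williamson O-alkylation of the phenoxide masks the acidic phenol for the organolithium step.

**Step 5**
Reactants: 13 1-(benzyloxy)-4-bromo-2-methoxybenzene; 11 (3R,4S,5R)-5-(3,4-dimethoxyphenyl)-3,4-dimethyldihydrofuran-2(3H)-one
Product: 15 (3R,4S,5R)-2-[4-(benzyloxy)-3-methoxyphenyl]-5-(3,4-dimethoxyphenyl)-3,4-dimethyltetrahydrofuran-2-ol (C2 anomers, in equilibrium with the open γ-hydroxy ketone; used crude), via [4-(benzyloxy)-3-methoxyphenyl]lithium 14 (not isolated)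
Conditions: 13 (1.3 equiv), nBuLi (1.25 equiv), THF, −78 °C, 30 min; then 11, −78 °C, 1 h; aq. NH4Cl at −78 °C
Reagents that add atoms: none
Why: Bromine–lithium exchange followed by 1,2-addition of the aryllithium to the γ-lactone should stop at the lithium hemiketal at −78 °C, which prevents a second addition and leaves the enolisable C3 centre untouched; the C2 anomer mixture is of no consequence.

**Step 6**
Reactants: 15 (3R,4S,5R)-2-[4-(benzyloxy)-3-methoxyphenyl]-5-(3,4-dimethoxyphenyl)-3,4-dimethyltetrahydrofuran-2-ol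
Product: 17 (2S,3R,4S,5R)-2-[4-(benzyloxy)-3-methoxyphenyl]-5-(3,4-dimethoxyphenyl)-3,4-dimethyltetrahydrofuran (all-cis), via 2-aryl oxocarbenium ion 16 (not isolated)
Conditions: Et3SiH (3 equiv), then BF3·OEt2 (2 equiv), CH2Cl2, −78 °C; Et3N then aq. NaHCO3 at −78 °C
Reagents that add atoms: none
Why: BF3·OEt2 ionises the hemiketal and Et3SiH delivers hydride to oxocarbenium ion 16 (reductive deoxygenation of a lactol) on the face opposite the C3 methyl, which is also the face away from the C4 methyl and ring A, so ring B ends cis to all three and C2 is set as S; −78 °C is held to suppress loss of the C3 proton and benzylic ionisation.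

**Step 7**
Reactants: 17 (2S,3R,4S,5R)-2-[4-(benzyloxy)-3-methoxyphenyl]-5-(3,4-dimethoxyphenyl)-3,4-dimethyltetrahydrofuran
Product: 18 4-[(2S,3R,4S,5R)-5-(3,4-dimethoxyphenyl)-3,4-dimethyltetrahydrofuran-2-yl]-2-methoxyphenol
Conditions: H2 (1 atm), 10% Pd/C, EtOAc, rt, stopped when 17 is consumed
Reagents that add atoms: none
Why: Hydrogenolysis of the unhindered aryl benzyl ether should be much faster than cleavage of the hindered ring C–O bonds under these mild conditions.

**Step 8**
Reactants: 18 4-[(2S,3R,4S,5R)-5-(3,4-dimethoxyphenyl)-3,4-dimethyltetrahydrofuran-2-yl]-2-methoxyphenol; 19 methyl (R)-lactate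
Product: 20 methyl (S)-2-{4-[(2S,3R,4S,5R)-5-(3,4-dimethoxyphenyl)-3,4-dimethyltetrahydrofuran-2-yl]-2-methoxyphenoxy}propanoate
Conditions: 19 (1.5 equiv), PPh3 (1.5 equiv), DIAD (1.5 equiv), THF, 0 °C → rt
Reagents that add atoms: none
Why: Mitsunobu etherification displaces the activated lactate hydroxyl by the phenol with clean inversion, so the (R)-lactate gives C8 as S.

**Step 9**
Reactants: 20 methyl (S)-2-{4-[(2S,3R,4S,5R)-5-(3,4-dimethoxyphenyl)-3,4-dimethyltetrahydrofuran-2-yl]-2-methoxyphenoxy}propanoate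
Product: 21 (S)-2-{4-[(2S,3R,4S,5R)-5-(3,4-dimethoxyphenyl)-3,4-dimethyltetrahydrofuran-2-yl]-2-methoxyphenoxy}-N-methoxy-N-methylpropanamide
Conditions: MeNHOMe·HCl (3 equiv), iPrMgCl (6 equiv), THF, −20 °C → −10 °C; aq. NH4Cl
Reagents that add atoms: N,O-dimethylhydroxylamine hydrochloride, CNOC.Cl
Why: Aminolysis of the ester by the chloromagnesium amide of N,O-dimethylhydroxylamine (Weinreb amide formation) proceeds at low temperature, where the C8 centre should not be enolised.

**Step 10**
Reactants: 21 (S)-2-{4-[(2S,3R,4S,5R)-5-(3,4-dimethoxyphenyl)-3,4-dimethyltetrahydrofuran-2-yl]-2-methoxyphenoxy}-N-methoxy-N-methylpropanamide; 22 3,4-dimethoxyphenylmagnesium bromide (commercial 0.5 M solution in THF)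
Product: 23 (S)-1-(3,4-dimethoxyphenyl)-2-{4-[(2S,3R,4S,5R)-5-(3,4-dimethoxyphenyl)-3,4-dimethyltetrahydrofuran-2-yl]-2-methoxyphenoxy}propan-1-one
Conditions: 22 (2.5 equiv), THF, 0 °C → rt; cold aq. NH4Cl at 0 °C
Reagents that add atoms: none
Why: Weinreb ketone synthesis: the magnesium-chelated tetrahedral adduct blocks over-addition and releases the base-sensitive α-aryloxy ketone only on the cold, buffered quench.

**Step 11**
Reactants: 23 (S)-1-(3,4-dimethoxyphenyl)-2-{4-[(2S,3R,4S,5R)-5-(3,4-dimethoxyphenyl)-3,4-dimethyltetrahydrofuran-2-yl]-2-methoxyphenoxy}propan-1-one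
Product: 24 (1R,2S)-1-(3,4-dimethoxyphenyl)-2-{4-[(2S,3R,4S,5R)-5-(3,4-dimethoxyphenyl)-3,4-dimethyltetrahydrofuran-2-yl]-2-methoxyphenoxy}propan-1-ol (target)
Conditions: Zn(BH4)2 (2 equiv, Et2O solution), Et2O/THF, −20 °C → 0 °C; aq. NH4Cl
Reagents that add atoms: none
Why: Chelation-controlled reduction (Cram chelate): zinc bridges the carbonyl oxygen and the α-aryloxy oxygen, and hydride enters from the side of the C8 hydrogen, anti to the C8 methyl, which should give the erythro (7R,8S) alcohol.

**Compound list**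
1 | 3,4-dimethoxybenzaldehyde | COc1ccc(C=O)cc1OC | starting material
2 | propyne | CC#C | starting material
3 | ethyl(prop-1-yn-1-yl)zinc | CC#C[Zn]CC | intermediate (not isolated)
4 | (S)-1-(3,4-dimethoxyphenyl)but-2-yn-1-ol | O[C@@H](c1ccc(OC)c(OC)c1)C#CC | intermediate
5 | methylmagnesium bromide | C[Mg]Br | starting material
6 | carbon dioxide | O=C=O | starting material
7 | bromomagnesium (S)-1-(3,4-dimethoxyphenyl)but-2-yn-1-olate | Br[Mg]O[C@@H](c1ccc(OC)c(OC)c1)C#CC | intermediate (not isolated)
8 | (S)-5-(3,4-dimethoxyphenyl)-3,4-dimethyl-2,5-dihydro-1,2-oxamagnesole (chelated alkenylmagnesium, further ligands omitted) | CC1=C(C)[C@H](c2ccc(OC)c(OC)c2)O[Mg]1 | intermediate (not isolated)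
9 | (S,Z)-4-(3,4-dimethoxyphenyl)-4-hydroxy-2,3-dimethylbut-2-enoic acid (magnesium salt in the flask) | OC(=O)/C(C)=C(C)\[C@@H](O)c1ccc(OC)c(OC)c1 | intermediate (not isolated)
10 | (S)-5-(3,4-dimethoxyphenyl)-3,4-dimethylfuran-2(5H)-one | O=C1O[C@@H](c2ccc(OC)c(OC)c2)C(C)=C1C | intermediate
11 | (3R,4S,5R)-5-(3,4-dimethoxyphenyl)-3,4-dimethyldihydrofuran-2(3H)-one | O=C1O[C@@H](c2ccc(OC)c(OC)c2)[C@@H](C)[C@H]1C | intermediate
12 | 4-bromo-2-methoxyphenol | COc1cc(Br)ccc1O | starting material
13 | 1-(benzyloxy)-4-bromo-2-methoxybenzene | COc1cc(Br)ccc1OCc1ccccc1 | intermediate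
14 | [4-(benzyloxy)-3-methoxyphenyl]lithium | [Li]c1ccc(OCc2ccccc2)c(OC)c1 | intermediate (not isolated)
15 | (3R,4S,5R)-2-[4-(benzyloxy)-3-methoxyphenyl]-5-(3,4-dimethoxyphenyl)-3,4-dimethyltetrahydrofuran-2-ol (C2 anomers) | OC1(c2ccc(OCc3ccccc3)c(OC)c2)O[C@@H](c2ccc(OC)c(OC)c2)[C@@H](C)[C@H]1C | intermediate
16 | (3R,4S,5R)-2-[4-(benzyloxy)-3-methoxyphenyl]-5-(3,4-dimethoxyphenyl)-3,4-dimethyl-4,5-dihydro-3H-furan-1-ium (oxocarbenium ion) | COc1cc(C2=[O+][C@@H](c3ccc(OC)c(OC)c3)[C@@H](C)[C@H]2C)ccc1OCc1ccccc1 | intermediate (not isolated)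
17 | (2S,3R,4S,5R)-2-[4-(benzyloxy)-3-methoxyphenyl]-5-(3,4-dimethoxyphenyl)-3,4-dimethyltetrahydrofuran | COc1cc([C@H]2O[C@@H](c3ccc(OC)c(OC)c3)[C@@H](C)[C@H]2C)ccc1OCc1ccccc1 | intermediate
18 | 4-[(2S,3R,4S,5R)-5-(3,4-dimethoxyphenyl)-3,4-dimethyltetrahydrofuran-2-yl]-2-methoxyphenol | COc1cc([C@H]2O[C@@H](c3ccc(OC)c(OC)c3)[C@@H](C)[C@H]2C)ccc1O | intermediate
19 | methyl (R)-lactate | C[C@@H](O)C(=O)OC | starting material
20 | methyl (S)-2-{4-[(2S,3R,4S,5R)-5-(3,4-dimethoxyphenyl)-3,4-dimethyltetrahydrofuran-2-yl]-2-methoxyphenoxy}propanoate | COC(=O)[C@H](C)Oc1ccc([C@H]2O[C@@H](c3ccc(OC)c(OC)c3)[C@@H](C)[C@H]2C)cc1OC | intermediate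
21 | (S)-2-{4-[(2S,3R,4S,5R)-5-(3,4-dimethoxyphenyl)-3,4-dimethyltetrahydrofuran-2-yl]-2-methoxyphenoxy}-N-methoxy-N-methylpropanamide | CON(C)C(=O)[C@H](C)Oc1ccc([C@H]2O[C@@H](c3ccc(OC)c(OC)c3)[C@@H](C)[C@H]2C)cc1OC | intermediate
22 | 3,4-dimethoxyphenylmagnesium bromide | COc1ccc([Mg]Br)cc1OC | starting material
23 | (S)-1-(3,4-dimethoxyphenyl)-2-{4-[(2S,3R,4S,5R)-5-(3,4-dimethoxyphenyl)-3,4-dimethyltetrahydrofuran-2-yl]-2-methoxyphenoxy}propan-1-one | COc1ccc(C(=O)[C@H](C)Oc2ccc([C@H]3O[C@@H](c4ccc(OC)c(OC)c4)[C@@H](C)[C@H]3C)cc2OC)cc1OC | intermediate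
24 | (1R,2S)-1-(3,4-dimethoxyphenyl)-2-{4-[(2S,3R,4S,5R)-5-(3,4-dimethoxyphenyl)-3,4-dimethyltetrahydrofuran-2-yl]-2-methoxyphenoxy}propan-1-ol | COc1ccc([C@@H](O)[C@H](C)Oc2ccc([C@H]3O[C@@H](c4ccc(OC)c(OC)c4)[C@@H](C)[C@H]3C)cc2OC)cc1OC | target

**Step count**
Total: 11 steps. Longest linear sequence: 10 steps (steps 1, 2, 3, 5, 6, 7, 8, 9, 10, 11 from 3,4-dimethoxybenzaldehyde); step 4 is a one-step side branch.

**Steps most likely to fail**

Step 2. Methyl transfer to the internal alkyne may be slow, and CO2 capture by the hindered, chelated alkenylmagnesium may lag behind its protonation, so that open-chain allylic alcohol is recovered. The C5–O bond may also ionise during acidic lactonisation and erode the enantiomeric purity. The fallback sets out from 4 and returns at 10. It separates the two events: the carbomagnesiation is run as before (CH3MgBr, CuI, THF), but alkenylmagnesium 8 is quenched with I2 at −78 °C to give (S,Z)-1-(3,4-dimethoxyphenyl)-3-iodo-2-methylbut-2-en-1-ol F1, which is isolated and shows whether the carbometalation is complete. The carbonyl carbon C2 is then introduced by carbonylative lactonisation (PdCl2(PPh3)2, CO 1 atm, K2CO3, THF, 40 °C): CO inserts into the C–I bond and the neighbouring hydroxyl captures the acylpalladium, closing butenolide 10 without any acidic, ionising work-up.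

Step 6. The oxocarbenium ion may lose its C3 proton to give an enol ether and reprotonate, or BF3·OEt2 may ionise the benzylic C–O bonds of the product; either path epimerises the strained all-cis array, and hydride delivery may not be fully face-selective. The fallback sets out from 15 and returns at 18. Lactol 15 is dehydrated on purpose (PPTS cat., toluene, 4 Å molecular sieves, 60 °C) to the cyclic enol ether (2R,3S)-5-[4-(benzyloxy)-3-methoxyphenyl]-2-(3,4-dimethoxyphenyl)-3,4-dimethyl-2,3-dihydrofuran F2. Hydrogenation over Pd/C (H2, EtOAc, rt) should add both hydrogens syn from the face away from the C4 methyl and ring A, which sets C2 and C3 together in the all-cis sense. The benzyl ether is cleaved in the same operation, so the sequence arrives at phenol 18.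

Step 10. The basic, rather sluggish electron-rich aryl Grignard may enolise the α-aryloxy amide or the liberated ketone, which would erode the C8 configuration on late-stage material. The fallback sets out from 18 (with 19) and returns at 23, replacing steps 8 to 10. The side-chain ketone is built separately. Methyl (R)-lactate 19 is converted into (R)-2-hydroxy-N-methoxy-N-methylpropanamide F3 (MeNHOMe·HCl, iPrMgCl, THF, −20 °C). Excess 22 then gives (R)-1-(3,4-dimethoxyphenyl)-2-hydroxypropan-1-one F4. Tosylation (TsCl, Et3N, DMAP cat., CH2Cl2, 0 °C) gives (R)-1-(3,4-dimethoxyphenyl)-1-oxopropan-2-yl 4-methylbenzenesulfonate F5. Phenol 18 is then alkylated with F5 under the non-nucleophilic phosphazene base BEMP (MeCN, rt). The SN2 displacement inverts the carbinol carbon and should give (S)-ketone 23 directly, without the ketone meeting an organometallic reagent.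

**Further compounds**
F1 | step 2 | (S,Z)-1-(3,4-dimethoxyphenyl)-3-iodo-2-methylbut-2-en-1-ol | O[C@@H](c1ccc(OC)c(OC)c1)/C(C)=C(/C)I
F2 | step 6 | (2R,3S)-5-[4-(benzyloxy)-3-methoxyphenyl]-2-(3,4-dimethoxyphenyl)-3,4-dimethyl-2,3-dihydrofuran | CC1=C(c2ccc(OCc3ccccc3)c(OC)c2)O[C@@H](c2ccc(OC)c(OC)c2)[C@H]1C
F3 | step 10 | (R)-2-hydroxy-N-methoxy-N-methylpropanamide | C[C@@H](O)C(=O)N(C)OC
F4 | step 10 | (R)-1-(3,4-dimethoxyphenyl)-2-hydroxypropan-1-one | C[C@@H](O)C(=O)c1ccc(OC)c(OC)c1
F5 | step 10 | (R)-1-(3,4-dimethoxyphenyl)-1-oxopropan-2-yl 4-methylbenzenesulfonate | C[C@@H](OS(=O)(=O)c1ccc(C)cc1)C(=O)c1ccc(OC)c(OC)c1
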